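In this closed, stirred vessel the reagent sits in the second phase and crosses into the reaction phase, where it meets the substrate and makes the target. You want to know what is finished by 3.0 min, so take the earlier runs from the earliest event to the latest.

| flask | substrate | reagent in the second phase | remark | time | volume of the second phase over the first |
|---|---|---|---|---|---|
| north-west | 0.15 M | 0.285 M | run made earlier |  |  |
| south | 0.60 M | 0.285 M | run made earlier |  |  |
| north-east | 0.30 M | 0.43 M | run made earlier |  |  |
| flask | 0.30 M | 0.285 M |  | 3.0 min | 0.25 |

- north-west (time / min: target / %, substrate / %): 0.250: 15.0, 83.2; 0.667: 29.2, 48.2; 1.33: 22.8, 22.4; 2.00: 15.2, 12.7; 3.00: 7.7, 6.6; 4.00: 5.9, 3.7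
- south (time / min: target / %, substrate / %): 0.250: 10.7, 86.7; 0.667: 18.4, 68.6; 1.33: 14.6, 58.6; 2.00: 9.1, 55.5; 3.00: 5.3, 54.7; 4.00: 3.3, 55.0
- north-east (time / min: target / %, substrate / %): 0.333: 23.9, 67.7; 0.833: 28.5, 34.1; 1.50: 19.4, 18.4; 2.50: 10.4, 10.2; 4.00: 5.6, 6.1

(readings scatter by 0.5 percentage points)

- percentages count the substrate that a species holds: one side product counts as two
- in the second phase: reagent in the second phase; everything else is in the first
- charges count per volume of the first phase; a concentration in a rate is the amount of a species over the volume of its own phase; every rate counts per litre of the first phase
- steps thought possible: reagent in the reaction phase + target -> over-reacted product; reagent in the reaction phase <-> reagent in the second phase; substrate + reagent in the reaction phase -> target; target <-> isomer of the product; substrate + target -> side product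
- the earlier runs hold the two phases in the same ratio of volumes as the flask asked about

- amber: doubling the amount of reagent in the second phase, all else as stated
- green: doubling the transfer coefficient of the reagent in the second phase, all else as stated

- how much target there is at 3.0 min, in percent of the substrate charged
- the change that raises the amount of target at 3.0 min, in percent of the substrate charged most ("none" if none brings more than 2 percentage points) (amber / green / none)
- amount of target at 3.0 min, in percent of the substrate charged, after amber

On the first rung, the target climbs. In the north-west run the substrate is down to 48.2% at 0.667 min, and the target reads 29.2% there, its highest reading in that run.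

Next comes the reagent budget, where one reagent per substrate is the zero of the scale. The south run is charged with reagent at 47.5% of its substrate, and its substrate reads 55.5% at 2.00 min and 55.0% at 4.00 min: reagent is the limiting reagent there. The flask is charged at 95.0%, close to one reagent per substrate.

The last rung is the one to carry. Once the substrate in the south run stops falling, the target still falls, from 9.1% to 3.3%. The time in which it halves on that stretch, the tail half-life of the target, reads 1.37 min. The asked time is 2.19 of these and lies later than the highest target reading of the north-west run, so expect the flask past its peak.

My own estimate starts from the north-east run, with the same substrate charge and more reagent. Its 10.4% at 2.50 min, carried to 3.0 min with that half-life, gives 8.07% as my estimate for the north-east run, and I put the flask, charged with less reagent, somewhat above it.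

The forecast is higher than that estimate, at 11.5%, with none as the best change and 7.5% after amber: “By 3 min the target is already past its peak and decaying.”

The flask gives 9.60%, the best change is none, and amber gives 4.58%, while green shifts the target by −0.74 percentage points.

    reagent in the reaction phase + target → over-reacted product (k = 0.120 /M/s)
    reagent in the reaction phase ⇌ reagent in the second phase, rate k2*([reagent in the reaction phase] - [reagent in the second phase]/K2) per volume of the first phase (partition coefficient = 0.990, kL = 0.0140 /s)
    substrate + reagent in the reaction phase → target (k = 0.160 /M/s)
    target ⇌ isomer of the product (K = 11.0, k = 0.0160 /s)
    substrate + target → side product (k = 0.00410 /M/s)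

In the flask the target goes to the isomer of the product with a forward half-life of 0.72 min, taken alone, which is shorter than the 3.0 min, while the path to side product, taken alone with the other concentrations as charged, has 9.4 min, longer than that time. At 3.0 min the isomer holds 42.3% and the side product 3.28%. The tail half-life takes the flask's 19.7% at 1.50 min to 9.22% at 3.0 min, against 9.60% in the flask. Carried to 12 min it gives 0.100%, but the flask left that long holds 4.46%.

All runs come from a simulation with made-up constants.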